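(The runs come from a simulation from invented constants; scatter was added.)

The autumn run is my way in. At its temperature the starting material dies slowly, and I must say what three other temperatures leave.

| flask | starting material | other conformer | temperature | remark | time |
|---|---|---|---|---|---|
| autumn | 0.50 M (fed, over 2.5 h) | 0.084 M | 12 °C | run made earlier |  |
| dawn | 0.50 M (fed, over 2.5 h) | 0.19 M | 40 °C | run made earlier |  |
| winter | 1 M (fed, over 2.5 h) | 0.125 M | 12 °C | run made earlier |  |
| green | 0.50 M (fed, over 2.5 h) | 0.125 M | 25 °C |  | 30 h |
| violet | 0.50 M (fed, over 2.5 h) | 0.125 M | 0 °C |  | 30 h |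
| red | 0.50 M (fed, over 2.5 h) | 0.125 M | 50 °C |  | 30 h |

- autumn (time / h: target / %, starting material / %): 12.0: 7.2, 62.4; 25.0: 11.9, 43.1; 40.0: 15.0, 29.1; 50.0: 16.4, 21.6; 60.0: 17.0, 16.4
- dawn (time / h: target / %, starting material / %): 1.33: 10.9, 32.3; 2.50: 23.1, 37.9; 4.00: 32.5, 14.3; 8.00: 33.8, 1.1; 15.0: 27.0, 0.5
- winter (time / h: target / %, starting material / %): 5.00: 3.7, 79.2; 10.0: 6.5, 68.6; 15.0: 9.1, 59.1; 30.0: 13.3, 38.3; 60.0: 17.2, 16.8

(each reading ± 0.3 percentage points)

- the earlier runs were read with a standard deviation of 0.3 percentage points
- in a conversion other conformer counts as not yet reacted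
- percentages count the whole charge, also what has not yet gone in

- which flask leads in amount of target, in percent of the starting material and other conformer together charged ("all alike" within 1.5 percentage points) (green / violet / red / all alike)
- how much target is there at the end, in percent of the starting material and other conformer together charged: green
- how much target is there at the end, in percent of the starting material and other conformer together charged: violet
- how much target is there at the end, in percent of the starting material and other conformer together charged: red

In the autumn run the starting material falls from 62.4% to 16.4% between 12.0 h and 60.0 h, a constant of 0.0278 h⁻¹. Does it depend on the charge? The winter run, with twice the charge, gives 0.0282 h⁻¹, about the same, so I treat the decay as first order. The dawn run gives 0.641 h⁻¹. Taking the logarithm as straight in temperature, I get 0.00726 h⁻¹ for violet, 0.119 h⁻¹ for green and 1.97 h⁻¹ for red.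

Starting material is 85.6% of the autumn charge and 72.5% of the dawn charge, and the rest is other conformer, which never was starting material gone. Target per starting material gone, a selectivity, therefore reads 31.0% at 12.0 h in the autumn run and 47.4% at 8.00 h in the dawn run. Violet has 80.0% of its charge as starting material, so with the autumn share it should reach 4.85%. The feed hardly objects, since 2.5 h is short against 30 h. Green has the same charge, and with the geometric mean of the two shares it should reach 29.8%.

But target also falls. In the dawn run it drops from 33.8% to 27.0% between 8.00 h and 15.0 h, which gives the loss half-life of target, 21.6 h. I scale it like the starting material's constant, though nothing tests that. For green this gives 116 h, longer than the time, so I leave green as it stands. For red it gives 7.05 h. In red the starting material's half-life of 0.353 h is shorter than the feed, so target peaks near the end of the feed. From the dawn peak, red falls to 2.26%.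

The forecast also puts green first, at 25% against my 29.8%, with violet at 4.5% against my 4.85% and red at 6% against my 2.26%: “Green is the best balance”.

The flask gives 25.8% in green, 3.78% in violet and 12.9% in red, and green leads.

    starting material ⇌ other conformer (K = 0.422, k = 0.00252 min⁻¹, Ea = 103 kJ mol⁻¹, ΔH = −51.0 kJ mol⁻¹)
    starting material → target (k = 0.00103 min⁻¹, Ea = 94.0 kJ mol⁻¹)
    other conformer → isomer of the product A (k = 0.00767 min⁻¹, Ea = 92.0 kJ mol⁻¹)
    target ⇌ isomer of the product A (K = 3.36, k = 1.66 × 10⁻⁴ min⁻¹, Ea = 101 kJ mol⁻¹, ΔH = 22.0 kJ mol⁻¹)
    target ⇌ isomer of the product B (K = 0.352, k = 0.00422 min⁻¹, Ea = 100 kJ mol⁻¹, ΔH = −33.0 kJ mol⁻¹)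
    (constants at 25 °C)

Red is where my half-life parts from the flask. Red holds 14.6% of target at 15.0 h and 12.9% at 30.0 h, where 7.05 h asks for a steep fall, and at 300 h it still holds 12.8%. The relaxation half-life of target and isomer of the product A by that step alone in red, 2.59 h, is short against the time. On the neighbour, red run at 75 °C, the same scaling gives 0.428 h, so 64.3 half-lives pass after the feed. That neighbour holds 7.65% of target at 30.0 h.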